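Locants: ring N1, C2 (CH3), C3 (OH), C6; side chain C1'–C16' counted from C6 (OH on C4' and C15'). The ring is the all-equatorial 2,6-cis/2,3-trans isomer.
Key disconnection C5'–C6': both atoms are unbranched CH2 groups of the (CH2)10 spacer and C5' lies β to the oxygen on C4', so O–C4'–C5'(CO2H) is the retron of a β-oxy carboxylic acid. The bond is formed by anodic decarboxylative cross-coupling (mixed Kolbe electrolysis) of the finished piperidine acid with (S)-11-acetoxydodecanoic acid, and only one deprotection follows.
The carboxyl carbon on C5' is a traceless control element. As β-keto ester it lets Ru-(R)-BINAP set C4', as benzyl ester it stands by while the other chain end is activated, and it finally leaves as CO2.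
The C12 acid arises by the same reaction type (bond C13'–C14') from (S)-3-acetoxybutanoic acid and mono-tert-butyl sebacate. Ring C2 and C3 come from D-alaninol by Felkin–Anh ethynylation.
Ring order: a temporary δ-lactone (closed in step 6, opened in step 7 when the acetylide forms C5–C6), then the piperidine, the only ring of the target, closed at N1–C6 in step 9 by a hydrogenation/reductive amination cascade.

Key step: step 14

Remark: the free base is taken as the form of the target, and all starting materials in the list are taken to be catalogue compounds.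

Step 1
Reactants: 1 (R)-2-aminopropan-1-ol (D-alaninol)
Product: 2 (R)-2-(dibenzylamino)propan-1-ol
Conditions: BnBr (2.1 equiv), K2CO3, MeCN, reflux
Reagents that add atoms: benzyl bromide, BrCc1ccccc1
Why: Double SN2 N-benzylation of the primary amine; under carbonate conditions the hydroxyl group is far less nucleophilic, and the stereocentre (ring C2, R, from the chiral pool) is not touched.

Step 2
Reactants: 2 (R)-2-(dibenzylamino)propan-1-ol
Product: 3 (R)-2-(dibenzylamino)propanal
Conditions: (COCl)2, DMSO, CH2Cl2, −78 °C; Et3N, −78 → 0 °C; used crude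
Reagents that add atoms: none
Why: The Swern oxidation runs at low temperature without acid or strong base, so the α-(dibenzylamino) aldehyde should form without enolisation and is used at once.

Step 3
Reactants: 3 (R)-2-(dibenzylamino)propanal; 4 ethynylmagnesium bromide
Product: 5 (3S,4R)-4-(dibenzylamino)pent-1-yn-3-ol
Conditions: THF, −40 → 0 °C; aqueous work-up
Reagents that add atoms: none
Why: Grignard 1,2-addition under Felkin–Anh (non-chelation) control; the bulky, non-chelating NBn2 group stands anti to the incoming acetylide, which should give the anti amino alcohol and so set ring C3 as S.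

Step 4
Reactants: 6 methyl 5-chloro-5-oxopentanoate; 7 2,2-dimethyl-1,3-dioxane-4,6-dione (Meldrum's acid)
Product: 9 1-benzyl 7-methyl 3-oxoheptanedioate, via acyl Meldrum's acid 8 (not isolated)
Conditions: pyridine (2 equiv), CH2Cl2, 0 °C → rt; then BnOH, toluene, reflux
Reagents that add atoms: benzyl alcohol, OCc1ccccc1
Why: C-acylation of Meldrum's acid, then thermal loss of acetone and CO2 through an acylketene that benzyl alcohol traps, is the standard β-keto ester synthesis; the remote methyl ester is inert.

Step 5
Reactants: 9 1-benzyl 7-methyl 3-oxoheptanedioate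
Product: 10 1-benzyl 7-methyl (3R)-3-hydroxyheptanedioate
Conditions: H2 (10 bar), RuCl2[(R)-BINAP] (0.2 mol %), MeOH, 50 °C
Reagents that add atoms: none
Why: Noyori asymmetric hydrogenation; the ketone and the β-ester carbonyl chelate Ru-(R)-BINAP, hydride goes to one face and sets C3 as R (the future C4'), while the non-chelating distal ester and the benzyl group are left alone.

Step 6
Reactants: 10 1-benzyl 7-methyl (3R)-3-hydroxyheptanedioate
Product: 11 benzyl 2-[(2R)-6-oxooxan-2-yl]acetate
Conditions: p-TsOH·H2O (5 mol %), toluene, 80 °C, MeOH distilled off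
Reagents that add atoms: none
Why: Acid-catalysed intramolecular transesterification (6-exo-trig lactonisation) can only engage the methyl ester, since the benzyl ester would give a strained β-lactone; the temporary ring masks the C4' oxygen and activates the distal carbonyl.

Step 7
Reactants: 5 (3S,4R)-4-(dibenzylamino)pent-1-yn-3-ol; 11 benzyl 2-[(2R)-6-oxooxan-2-yl]acetate
Product: 13 benzyl (3R,10S,11R)-11-(dibenzylamino)-3,10-dihydroxy-7-oxododec-8-ynoate, via dilithiated alkynol 12 (not isolated)
Conditions: 5, n-BuLi (2.0 equiv), THF, −78 °C; then 11 (1.0 equiv), −78 °C; AcOH (2.2 equiv) quench at −78 °C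
Reagents that add atoms: none
Why: Addition of a lithium acetylide to a δ-lactone to give a δ-hydroxy ynone; the lactone is much more electrophilic than the acyclic benzyl ester, and its tetrahedral adduct should persist at −78 °C until the acidic quench, which prevents a second addition and leaves all stereocentres untouched.

Step 8
Reactants: 13 benzyl (3R,10S,11R)-11-(dibenzylamino)-3,10-dihydroxy-7-oxododec-8-ynoate
Product: 14 benzyl (3R,10S,11R)-3,10-bis[(tert-butyldimethylsilyl)oxy]-11-(dibenzylamino)-7-oxododec-8-ynoate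
Conditions: TBSOTf (2.4 equiv), 2,6-lutidine, CH2Cl2, −78 → 0 °C
Reagents that add atoms: tert-butyldimethylsilyl triflate, CC(C)(C)[Si](C)(C)OS(=O)(=O)C(F)(F)F
Why: O-silylation with a silyl triflate and a hindered base is faster than any reaction at the ynone and blocks both hydroxyl groups, so that furan formation and spiroketalisation of a dihydroxy ketone cannot compete in the next step.

Step 9
Reactants: 14 benzyl (3R,10S,11R)-3,10-bis[(tert-butyldimethylsilyl)oxy]-11-(dibenzylamino)-7-oxododec-8-ynoate
Product: 17 (3R)-3-[(tert-butyldimethylsilyl)oxy]-6-{(2S,5S,6R)-5-[(tert-butyldimethylsilyl)oxy]-6-methylpiperidin-2-yl}hexanoic acid, via amino keto acid 15 (not isolated), via cyclic imine 16 (not isolated)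
Conditions: H2 (3 bar), Pd(OH)2/C, EtOH–EtOAc (1:1), rt
Reagents that add atoms: none
Why: Hydrogenation/hydrogenolysis/intramolecular reductive amination cascade; saturation of the alkyne and loss of three benzyl groups free the amine and the acid, 6-exo-trig condensation on the ketone closes N1–C6, and the cyclic imine should take up hydrogen on the face opposite the C2 methyl group, which places the chain equatorial and sets C6 as S (2,6-cis).

Step 10
Reactants: 17 (3R)-3-[(tert-butyldimethylsilyl)oxy]-6-{(2S,5S,6R)-5-[(tert-butyldimethylsilyl)oxy]-6-methylpiperidin-2-yl}hexanoic acid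
Product: 18 (3R)-6-{(2S,5S,6R)-1-(tert-butoxycarbonyl)-5-[(tert-butyldimethylsilyl)oxy]-6-methylpiperidin-2-yl}-3-[(tert-butyldimethylsilyl)oxy]hexanoic acid
Conditions: Boc2O (3 equiv), Et3N, dioxane–H2O, 50 °C; citric acid work-up
Reagents that add atoms: di-tert-butyl dicarbonate, CC(C)(C)OC(=O)OC(=O)OC(C)(C)C
Why: Carbamate formation at the secondary amine removes the oxidisable lone pair before the anodic step; the aqueous medium returns any activated carboxylate to the acid, and excess reagent and heat answer the hindrance by C2 and C6.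

Step 11
Reactants: 19 (S)-3-hydroxybutanoic acid
Product: 20 (S)-3-acetoxybutanoic acid
Conditions: AcCl, CH2Cl2, 0 °C → rt; aqueous work-up
Reagents that add atoms: acetyl chloride, CC(=O)Cl
Why: Base-free O-acetylation avoids β-elimination to crotonic acid and leaves the stereocentre, the future C15' (S), untouched.

Step 12
Reactants: 20 (S)-3-acetoxybutanoic acid; 21 10-(tert-butoxy)-10-oxodecanoic acid (mono-tert-butyl sebacate)
Product: 22 tert-butyl (11S)-11-acetoxydodecanoate
Conditions: 20 (3 equiv), 21 (1 equiv), NaOMe (5 % of total acid), MeOH, undivided cell, Pt anode/Pt cathode, 150–250 mA cm−2, 20–30 °C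
Reagents that add atoms: none
Why: Mixed Kolbe electrolysis of an O-acetyl β-hydroxy acid with a diacid half-ester, a long-established pairing; both carboxylates give primary radicals at platinum that combine to the C13'–C14' bond, the excess of the cheaper acid 20 favours the cross product, and the stereocentre β to the radical is untouched.

Step 13
Reactants: 22 tert-butyl (11S)-11-acetoxydodecanoate
Product: 23 (11S)-11-acetoxydodecanoic acid
Conditions: TFA–CH2Cl2 (1:2), rt
Reagents that add atoms: none
Why: Acidolysis of the tert-butyl ester (E1 loss of 2-methylpropene) leaves the secondary acetate intact.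

Step 14
Reactants: 18 (3R)-6-{(2S,5S,6R)-1-(tert-butoxycarbonyl)-5-[(tert-butyldimethylsilyl)oxy]-6-methylpiperidin-2-yl}-3-[(tert-butyldimethylsilyl)oxy]hexanoic acid; 23 (11S)-11-acetoxydodecanoic acid
Product: 24 tert-butyl (2R,3S,6S)-6-{(4S,15S)-15-acetoxy-4-[(tert-butyldimethylsilyl)oxy]hexadecyl}-3-[(tert-butyldimethylsilyl)oxy]-2-methylpiperidine-1-carboxylate
Conditions: 18 (1 equiv), 23 (4 equiv), NaOMe (5 % of total acid), MeOH, undivided cell, smooth Pt anode/Pt cathode, 150–250 mA cm−2, 30–40 °C, electrolysis until the acids are consumed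
Reagents that add atoms: none
Why: Mixed Kolbe electrolysis: both carboxylates are adsorbed on the platinum anode, each loses one electron and CO2, and the two primary radicals (C5' from 18, C6' from 23) combine in the reaction layer, so that one operation deletes both activating carboxyl carbons and delivers the complete C22N skeleton with all five stereocentres in place. The closest known reaction type is the anodic cross-coupling of O-protected 3-hydroxyalkanoic acids with fatty acids or diacid half-esters, as already used in step 12. No ring is closed and no stereocentre is created; the nearest one, C4', is β to the radical centre, never becomes planar and is carried through, and a C5' radical, unlike a C5' carbanion or organometal, does not expel the β-silyloxy group. Hetero- over homo-coupling is secured statistically by the fourfold excess of the simple partner 23, whose symmetrical dimer is an unpolar diester that chromatography removes. Radical coupling over two-electron (Hofer–Moest) pathways is secured by the unbranched, unstabilised primary radicals, smooth platinum, high current density and weakly acidic methanol. Oxidation elsewhere is held back because the carboxylate layer shields the anode, the nitrogen is a carbamate whose two α-C–H bonds are tertiary and hindered, and silyl ethers and acetate are not oxidised in this window.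

Step 15
Reactants: 24 tert-butyl (2R,3S,6S)-6-{(4S,15S)-15-acetoxy-4-[(tert-butyldimethylsilyl)oxy]hexadecyl}-3-[(tert-butyldimethylsilyl)oxy]-2-methylpiperidine-1-carboxylate
Product: 26 (2R,3S,6S)-6-[(4S,15S)-4,15-dihydroxyhexadecyl]-2-methylpiperidin-3-ol, via piperidinium chloride 25 (not isolated)
Conditions: 3 M HCl in MeOH, 45 °C; then aq. NaOH, extraction
Reagents that add atoms: none
Why: Acid-catalysed solvolysis removes all four protecting groups in one operation (Boc acidolysis, methanolysis of both silyl ethers, transesterification of the acetate) without breaking any C–O or C–N bond at a stereocentre.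

Compound list
1 | (R)-2-aminopropan-1-ol (D-alaninol) | OC[C@@H](C)N | starting material
2 | (R)-2-(dibenzylamino)propan-1-ol | OC[C@@H](C)N(Cc1ccccc1)Cc1ccccc1 | intermediate
3 | (R)-2-(dibenzylamino)propanal | O=C[C@@H](C)N(Cc1ccccc1)Cc1ccccc1 | intermediate
4 | ethynylmagnesium bromide | C#C[Mg]Br | starting material
5 | (3S,4R)-4-(dibenzylamino)pent-1-yn-3-ol | C#C[C@H](O)[C@@H](C)N(Cc1ccccc1)Cc1ccccc1 | intermediate
6 | methyl 5-chloro-5-oxopentanoate | COC(=O)CCCC(=O)Cl | starting material
7 | 2,2-dimethyl-1,3-dioxane-4,6-dione (Meldrum's acid) | CC1(C)OC(=O)CC(=O)O1 | starting material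
8 | methyl 5-(2,2-dimethyl-4,6-dioxo-1,3-dioxan-5-ylidene)-5-hydroxypentanoate (acyl Meldrum's acid, enol form) | COC(=O)CCCC(O)=C1C(=O)OC(C)(C)OC1=O | intermediate
9 | 1-benzyl 7-methyl 3-oxoheptanedioate | COC(=O)CCCC(=O)CC(=O)OCc1ccccc1 | intermediate
10 | 1-benzyl 7-methyl (3R)-3-hydroxyheptanedioate | O=C(OCc1ccccc1)C[C@H](O)CCCC(=O)OC | intermediate
11 | benzyl 2-[(2R)-6-oxooxan-2-yl]acetate | O=C(OCc1ccccc1)C[C@H]1CCCC(=O)O1 | intermediate
12 | dilithio derivative of 5 (lithium alkoxide and lithium acetylide) | [Li]C#C[C@H](O[Li])[C@@H](C)N(Cc1ccccc1)Cc1ccccc1 | intermediate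
13 | benzyl (3R,10S,11R)-11-(dibenzylamino)-3,10-dihydroxy-7-oxododec-8-ynoate | O=C(OCc1ccccc1)C[C@H](O)CCCC(=O)C#C[C@H](O)[C@@H](C)N(Cc1ccccc1)Cc1ccccc1 | intermediate
14 | benzyl (3R,10S,11R)-3,10-bis[(tert-butyldimethylsilyl)oxy]-11-(dibenzylamino)-7-oxododec-8-ynoate | O=C(OCc1ccccc1)C[C@H](O[Si](C)(C)C(C)(C)C)CCCC(=O)C#C[C@H](O[Si](C)(C)C(C)(C)C)[C@@H](C)N(Cc1ccccc1)Cc1ccccc1 | intermediate
15 | (3R,10S,11R)-11-amino-3,10-bis[(tert-butyldimethylsilyl)oxy]-7-oxododecanoic acid | OC(=O)C[C@H](O[Si](C)(C)C(C)(C)C)CCCC(=O)CC[C@H](O[Si](C)(C)C(C)(C)C)[C@@H](C)N | intermediate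
16 | (3R)-3-[(tert-butyldimethylsilyl)oxy]-6-{(2R,3S)-3-[(tert-butyldimethylsilyl)oxy]-2-methyl-2,3,4,5-tetrahydropyridin-6-yl}hexanoic acid | OC(=O)C[C@H](O[Si](C)(C)C(C)(C)C)CCCC1=N[C@H](C)[C@@H](O[Si](C)(C)C(C)(C)C)CC1 | intermediate
17 | (3R)-3-[(tert-butyldimethylsilyl)oxy]-6-{(2S,5S,6R)-5-[(tert-butyldimethylsilyl)oxy]-6-methylpiperidin-2-yl}hexanoic acid | OC(=O)C[C@H](O[Si](C)(C)C(C)(C)C)CCC[C@H]1CC[C@H](O[Si](C)(C)C(C)(C)C)[C@@H](C)N1 | intermediate
18 | (3R)-6-{(2S,5S,6R)-1-(tert-butoxycarbonyl)-5-[(tert-butyldimethylsilyl)oxy]-6-methylpiperidin-2-yl}-3-[(tert-butyldimethylsilyl)oxy]hexanoic acid | OC(=O)C[C@H](O[Si](C)(C)C(C)(C)C)CCC[C@H]1CC[C@H](O[Si](C)(C)C(C)(C)C)[C@@H](C)N1C(=O)OC(C)(C)C | intermediate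
19 | (S)-3-hydroxybutanoic acid | C[C@H](O)CC(=O)O | starting material
20 | (S)-3-acetoxybutanoic acid | C[C@H](OC(C)=O)CC(=O)O | intermediate
21 | 10-(tert-butoxy)-10-oxodecanoic acid (mono-tert-butyl sebacate) | CC(C)(C)OC(=O)CCCCCCCCC(=O)O | starting material
22 | tert-butyl (11S)-11-acetoxydodecanoate | C[C@H](OC(C)=O)CCCCCCCCCC(=O)OC(C)(C)C | intermediate
23 | (11S)-11-acetoxydodecanoic acid | C[C@H](OC(C)=O)CCCCCCCCCC(=O)O | intermediate
24 | tert-butyl (2R,3S,6S)-6-{(4S,15S)-15-acetoxy-4-[(tert-butyldimethylsilyl)oxy]hexadecyl}-3-[(tert-butyldimethylsilyl)oxy]-2-methylpiperidine-1-carboxylate | C[C@H](OC(C)=O)CCCCCCCCCC[C@H](O[Si](C)(C)C(C)(C)C)CCC[C@H]1CC[C@H](O[Si](C)(C)C(C)(C)C)[C@@H](C)N1C(=O)OC(C)(C)C | intermediate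
25 | (2R,3S,6S)-6-[(4S,15S)-4,15-dihydroxyhexadecyl]-3-hydroxy-2-methylpiperidinium chloride | C[C@H](O)CCCCCCCCCC[C@H](O)CCC[C@H]1CC[C@H](O)[C@@H](C)[NH2+]1.[Cl-] | intermediate
26 | (2R,3S,6S)-6-[(4S,15S)-4,15-dihydroxyhexadecyl]-2-methylpiperidin-3-ol | C[C@H](O)CCCCCCCCCC[C@H](O)CCC[C@H]1CC[C@H](O)[C@@H](C)N1 | target

Total step count: 15. Longest linear sequence: 9 steps (1, 2, 3, 7, 8, 9, 10, 14, 15).

Steps most likely to fail

1. Step 14. Homo-coupling and disproportionation of the radicals may outrun the hetero-coupling. Over-oxidation of the C5' radical to carbocation chemistry, anodic oxidation next to nitrogen, or passivation of the anode by the lipophilic substrate may consume the valuable acid. The fallback leaves the anodic radical–radical combination for a cathodic, nickel-templated coupling and sets out from 18 and 23. Each acid is esterified with N-hydroxyphthalimide (DIC, cat. DMAP, CH2Cl2) to give the 1,3-dioxoisoindolin-2-yl ester of 18 F1 and the 1,3-dioxoisoindolin-2-yl ester of 23 F2. The two redox-active esters (F2 in excess) are joined by nickel-electrocatalytic doubly decarboxylative cross-coupling (NiCl2·6H2O, terpyridine-type ligand, NaI, DMF, sacrificial Zn anode, carbon or Ni-foam cathode, constant current, rt). Each ester is reduced and loses CO2 and phthalimide, and the C5'–C6' bond forms at nickel, so nothing in the molecule sees an oxidising potential. The fallback comes back to the route at 24.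

2. Step 7. Four processes may erode the ynone:
   - attack of the acetylide or the alkoxide at the benzyl ester;
   - premature collapse of the tetrahedral adduct followed by a second addition;
   - base-induced elimination across C2–C3 of the ester;
   - propargyl–allenyl isomerisation of the γ-hydroxy ynone.

   The fallback replaces the organolithium addition by a palladium/copper-catalysed acyl Sonogashira coupling under amine base and sets out from 11 and 5. The lactone of 11 is saponified selectively (LiOH, 1.0 equiv, THF–H2O, 0 °C) to lithium (5R)-7-(benzyloxy)-5-hydroxy-7-oxoheptanoate F3. Persilylation (TBSCl, imidazole, DMF) gives 1-benzyl 7-(tert-butyldimethylsilyl) (3R)-3-[(tert-butyldimethylsilyl)oxy]heptanedioate F4. The silyl ester is converted under neutral conditions ((COCl)2, cat. DMF, CH2Cl2) into benzyl (3R)-3-[(tert-butyldimethylsilyl)oxy]-7-chloro-7-oxoheptanoate F5. In parallel 5 is silylated (TBSCl, imidazole, DMF) to (2R,3S)-N,N-dibenzyl-3-[(tert-butyldimethylsilyl)oxy]pent-4-yn-2-amine F6. Coupling of F5 with F6 (PdCl2(PPh3)2, CuI, Et3N, THF, rt) comes back to the route at 14 and bypasses 13.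

3. Step 10. Acylation of the nitrogen, which is flanked by the substituted carbons C2 and C6, may be too slow, and activation of the carboxylate by the dicarbonate may compete. The fallback changes the protecting group class and the end game and sets out from 17. The more reactive benzyl chloroformate under Schotten–Baumann conditions (aq. Na2CO3, dioxane, 0 °C → rt) should give (3R)-6-{(2S,5S,6R)-1-[(benzyloxy)carbonyl]-5-[(tert-butyldimethylsilyl)oxy]-6-methylpiperidin-2-yl}-3-[(tert-butyldimethylsilyl)oxy]hexanoic acid F7. This acid is electrolysed with 23 as in step 14 to benzyl (2R,3S,6S)-6-{(4S,15S)-15-acetoxy-4-[(tert-butyldimethylsilyl)oxy]hexadecyl}-3-[(tert-butyldimethylsilyl)oxy]-2-methylpiperidine-1-carboxylate F8. Hydrogenolysis in methanolic HCl (H2, Pd/C, 40 °C) removes the carbamate, both silyl ethers and the acetate in one operation. The fallback comes back to the route at 25 and, after basification, at 26.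

Further compounds
F1 | step 14 | 1,3-dioxoisoindolin-2-yl ester of 18 | O=C(C[C@H](O[Si](C)(C)C(C)(C)C)CCC[C@H]1CC[C@H](O[Si](C)(C)C(C)(C)C)[C@@H](C)N1C(=O)OC(C)(C)C)ON1C(=O)c2ccccc2C1=O
F2 | step 14 | 1,3-dioxoisoindolin-2-yl ester of 23 | C[C@H](OC(C)=O)CCCCCCCCCC(=O)ON1C(=O)c2ccccc2C1=O
F3 | step 7 | lithium (5R)-7-(benzyloxy)-5-hydroxy-7-oxoheptanoate | O=C(OCc1ccccc1)C[C@H](O)CCCC(=O)[O-].[Li+]
F4 | step 7 | 1-benzyl 7-(tert-butyldimethylsilyl) (3R)-3-[(tert-butyldimethylsilyl)oxy]heptanedioate | O=C(OCc1ccccc1)C[C@H](O[Si](C)(C)C(C)(C)C)CCCC(=O)O[Si](C)(C)C(C)(C)C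
F5 | step 7 | benzyl (3R)-3-[(tert-butyldimethylsilyl)oxy]-7-chloro-7-oxoheptanoate | O=C(OCc1ccccc1)C[C@H](O[Si](C)(C)C(C)(C)C)CCCC(=O)Cl
F6 | step 7 | (2R,3S)-N,N-dibenzyl-3-[(tert-butyldimethylsilyl)oxy]pent-4-yn-2-amine | C#C[C@H](O[Si](C)(C)C(C)(C)C)[C@@H](C)N(Cc1ccccc1)Cc1ccccc1
F7 | step 10 | (3R)-6-{(2S,5S,6R)-1-[(benzyloxy)carbonyl]-5-[(tert-butyldimethylsilyl)oxy]-6-methylpiperidin-2-yl}-3-[(tert-butyldimethylsilyl)oxy]hexanoic acid | OC(=O)C[C@H](O[Si](C)(C)C(C)(C)C)CCC[C@H]1CC[C@H](O[Si](C)(C)C(C)(C)C)[C@@H](C)N1C(=O)OCc1ccccc1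
F8 | step 10 | benzyl (2R,3S,6S)-6-{(4S,15S)-15-acetoxy-4-[(tert-butyldimethylsilyl)oxy]hexadecyl}-3-[(tert-butyldimethylsilyl)oxy]-2-methylpiperidine-1-carboxylate | C[C@H](OC(C)=O)CCCCCCCCCC[C@H](O[Si](C)(C)C(C)(C)C)CCC[C@H]1CC[C@H](O[Si](C)(C)C(C)(C)C)[C@@H](C)N1C(=O)OCc1ccccc1
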